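**Strategy.** The C20 formyl carbon on C10 and C13, alpha to the C12 ketone, form a retro-aldol pair. Reconnecting C13–C20 turns ring C into a bicyclo[2.2.2]octane whose carbons C9, C11, C12, C13, C20 and C10 are the resorcinol ring of a cheap coumarin. After dearomatising spiro-alkylation at C10, an intramolecular Diels–Alder reaction of the cyclohexa-2,4-dienone (diene C9=C11–C12=C13) with the tethered alkene C8=C14 forms C8–C9 and C13–C14, closing rings B and C at once and fixing C8 and C9. One copper-hydride-set centre (C5) relays to C4 and C10. Reduction at C20 and retro-aldol cleavage then free the aldehyde and the C13 enolate that closes ring D.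

Key step: step 11

Remark: gibberellane numbering (C1–C20) is used for all intermediates; C6 is carried as an epimer mixture from step 7 and set in step 16; (S)-DTBM-SEGPHOS is assumed to give the (4R) lactone in step 4 (otherwise its antipode is used).

Step 1
Reactants: 1 ethynyltrimethylsilane; 2 2,3-dibromoprop-1-ene
Product: 4 (4-bromopent-4-en-1-yn-1-yl)trimethylsilane, via trimethylsilylethynylmagnesium bromide 3 (not isolated)
Conditions: EtMgBr, THF, 0 → 40 °C; then 2, CuBr·SMe2 (5 mol %), 0 °C → rt
Reagents that add atoms: none
Why: Copper-catalysed coupling of an alkynyl Grignard reagent with the allylic bromide of 2 (SN2 and SN2′ attack give the same skipped enyne) should leave the vinyl bromide untouched for step 7.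

Step 2
Reactants: 5 resorcinol; 6 dimethyl 3-oxopentanedioate
Product: 7 methyl (7-hydroxy-2-oxo-2H-chromen-4-yl)acetate
Conditions: conc. H2SO4, 0 °C → rt
Reagents that add atoms: none
Why: Pechmann condensation (transesterification, ring closure para to the second hydroxyl, dehydration) should give the 7-hydroxycoumarin whose benzene ring supplies C9–C13 and C20 and whose lactone carbonyl is C19.

Step 3
Reactants: 7 methyl (7-hydroxy-2-oxo-2H-chromen-4-yl)acetate
Product: 8 methyl [7-(tert-butyldimethylsilyloxy)-2-oxo-2H-chromen-4-yl]acetate
Conditions: TBSCl, imidazole, DMF, rt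
Reagents that add atoms: tert-butyldimethylsilyl chloride, CC(C)(C)[Si](C)(C)Cl
Why: Standard imidazole-mediated silylation protects the phenol oxygen on C12 during the enolate steps.

Step 4
Reactants: 8 methyl [7-(tert-butyldimethylsilyloxy)-2-oxo-2H-chromen-4-yl]acetate
Product: 9 methyl [(4R)-7-(tert-butyldimethylsilyloxy)-2-oxochroman-4-yl]acetate
Conditions: Cu(OAc)2·H2O (3 mol %), (S)-DTBM-SEGPHOS (3 mol %), (EtO)2MeSiH, t-BuOH, toluene, rt
Reagents that add atoms: none
Why: Copper hydride-catalysed asymmetric conjugate reduction of a beta,beta-disubstituted unsaturated lactone delivers hydride to one face of C5 (coumarin C4) under ligand control and sets the only catalyst-made stereocentre.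

Step 5
Reactants: 9 methyl [(4R)-7-(tert-butyldimethylsilyloxy)-2-oxochroman-4-yl]acetate
Product: 10 methyl [(3R,4R)-7-(tert-butyldimethylsilyloxy)-3-methyl-2-oxochroman-4-yl]acetate (methyl trans to the side chain)
Conditions: LiN(SiMe3)2, THF, −78 °C; MeI, −78 → −40 °C
Reagents that add atoms: iodomethane, CI
Why: Enolate alkylation of the aryl lactone, whose alpha-hydrogens are more acidic than those of the methyl ester, puts the C18 methyl on C4 anti to the C5 side chain; this centre is re-enolised in step 6.

Step 6
Reactants: 10 methyl [(3R,4R)-7-(tert-butyldimethylsilyloxy)-3-methyl-2-oxochroman-4-yl]acetate; 11 1-chloro-3-iodopropane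
Product: 12 methyl [(3R,4S)-7-(tert-butyldimethylsilyloxy)-3-(3-chloropropyl)-3-methyl-2-oxochroman-4-yl]acetate (chloropropyl trans, methyl cis to the side chain)
Conditions: LiN(SiMe3)2, THF/DMPU, −78 °C; 11, −78 → −30 °C
Reagents that add atoms: none
Why: The second lactone enolate alkylation creates quaternary C4 with the electrophile entering anti to the pseudo-axial C5 side chain, so the C1–C3 arm ends trans to it, and the iodide terminus of 11 reacts in preference to the chloride.

Step 7
Reactants: 12 methyl [(3R,4S)-7-(tert-butyldimethylsilyloxy)-3-(3-chloropropyl)-3-methyl-2-oxochroman-4-yl]acetate; 4 (4-bromopent-4-en-1-yn-1-yl)trimethylsilane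
Product: 13 methyl 2-[chroman-4-yl unit of 12]-3-methylidene-6-(trimethylsilyl)hex-5-ynoate (C6 epimers; ring centres as in 12)
Conditions: LiNCy2, THF, −78 °C; ZnCl2, −78 °C → rt; 4, Pd(dba)2 (5 mol %), P(t-Bu)3 (5 mol %), rt
Reagents that add atoms: none
Why: Palladium-catalysed alpha-alkenylation of an ester zinc enolate (Negishi-type enolate coupling) forms C6–C8 with the alkene C8=C14 in place; C6 is the only enolisable position left and forms as an epimer mixture that step 16 equilibrates.

Step 8
Reactants: 13 silyl-protected alkenyl ester
Product: 14 methyl 2-[(3R,4S)-3-(3-chloropropyl)-7-hydroxy-3-methyl-2-oxochroman-4-yl]-3-methylidenehex-5-ynoate (C6 epimers)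
Conditions: Bu4NF, AcOH, THF, 0 °C → rt
Reagents that add atoms: none
Why: Acetic acid-buffered fluoride desilylation should free the phenol and the terminal alkyne without opening the aryl lactone.

Step 9
Reactants: 14 phenol chloride
Product: 15 spiro enol lactone: ring A closed, C10 spiro, cross-conjugated dienone with C12 ketone, C19(=O)–O–C20 lactone bridge retained
Conditions: Cs2CO3, NaI (20 mol %), MeCN (0.005 M), 60 °C
Reagents that add atoms: none
Why: Intramolecular para-alkylative dearomatisation of a phenolate (Winstein–Masamune ipso-alkylation, 6-exo-tet) lets the C12 phenoxide attack through C10 to close ring A, and the retained lactone bridge (bicyclo[3.3.1]) allows C1 to add only to the face of C10 anti to C6, which fixes the spiro centre.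

Step 10
Reactants: 15 spiro enol lactone
Product: 17 spiro cyclohexa-2,4-dienone with C20 ketone, C12 OTBS, C19 allyl ester and C7 methyl ester, via sodium dionate 16 (not isolated)
Conditions: NaOCH2CH=CH2 (1.0 equiv, from allyl alcohol and NaH), THF, −78 °C; then TBSCl, −78 °C → rt
Reagents that add atoms: allyl alcohol (as its sodium salt), C=CCO; tert-butyldimethylsilyl chloride, CC(C)(C)[Si](C)(C)Cl
Why: Alkoxide acyl substitution on the enol lactone (a vinylogous anhydride) gives the C19 allyl ester and a vinylogous carboxylate that is O-silylated at the less hindered oxygen on C12 to give the linearly conjugated dienone, and one equivalent of alkoxide at low temperature avoids deprotonation at C6.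

Step 11
Reactants: 17 spiro cyclohexa-2,4-dienone
Product: 18 cage ketone: bicyclo[2.2.2]octene with C11=C12(OTBS), C20 ketone bridging C10 and C13, rings A and B closed, propargyl on C8
Conditions: toluene (0.01 M), BHT (cat.), 130 °C, sealed tube
Reagents that add atoms: none
Why: A thermal concerted [4+2] cycloaddition (intramolecular Diels–Alder reaction) joins the dienone diene C9=C11–C12(OTBS)=C13 and the unactivated 1,1-disubstituted alkene C8=C14 held on C10 through C5–C6. The closest known reaction type is the intramolecular Diels–Alder reaction of 6-(but-3-enyl)cyclohexa-2,4-dienones to isotwistenones. Ring B (five-membered, C5–C6–C8–C9–C10) closes in the fused mode through C8–C9, and ring C (six-membered) closes by the cycloaddition itself, here as a bicyclo[2.2.2]octene with the temporary C10–C20 bridge. C8 and C9 are set by the tether: the alkene reaches only the dienone face syn to C5 and C8 must bond to the adjacent terminus C9, so H9 and C15 end cis and C14 lies on the side of C20, while C13 becomes a temporary bridgehead. The step needs isotwistane over twistane regiochemistry (three-atom tether, five-membered ring), alkene over alkyne (the alkyne would need a seven-membered tether ring) and cycloaddition over dienone dimerisation or aromatising retro-Michael cleavage through C6–H (spiro substitution, high dilution, no acid or base).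

Step 12
Reactants: 18 cage ketone
Product: 20 cage aldol with C20 carbinol and C12 ketone flanking C13, via cage alcohol 19 (not isolated)
Conditions: NaBH4, MeOH, −20 °C; then 1 M aq HCl, THF, 0 °C
Reagents that add atoms: none
Why: Borohydride reduction of the non-enolisable C20 ketone (its new centre is lost in step 13) followed by acid hydrolysis of the silyl enol ether should give the beta-hydroxy ketone.

Step 13
Reactants: 20 cage aldol
Product: 22 aldehyde with C20 formyl on C10, C12–C13 TBS enol ether and propargyl on C8, via potassium enolate 21 (not isolated)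
Conditions: KN(SiMe3)2 (1.05 equiv), THF, −78 → 0 °C; then TBSCl, −78 °C → rt
Reagents that add atoms: tert-butyldimethylsilyl chloride, CC(C)(C)[Si](C)(C)Cl
Why: Retro-aldol fragmentation of the potassium aldolate cleaves C13–C20 with release of the bicyclo[2.2.2]octane strain, giving the C20 aldehyde and regiospecifically the C12–C13 enolate, which O-silylation traps before it can equilibrate to the C11 side.

Step 14
Reactants: 22 silyl enol ether aldehyde
Product: 23 19-allyl 7-methyl diester of the target (ring D closed, C6 epimers)
Conditions: Ph3PAuCl (5 mol %), AgBF4 (5 mol %), CH2Cl2/H2O (10:1), rt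
Reagents that add atoms: none
Why: Gold-catalysed 5-exo-dig carbocyclisation of a silyl enol ether onto a terminal alkyne (Toste-type Conia-ene reaction) forms C13–C16 and the exocyclic methylene, and the bridge from C8 allows only the C13 configuration with C16 syn to C15.

Step 15
Reactants: 23 allyl methyl diester
Product: 24 19-acid 7-methyl ester (C6 epimers)
Conditions: Pd(PPh3)4 (5 mol %), morpholine, THF, rt
Reagents that add atoms: none
Why: Palladium-catalysed deallylation (Tsuji–Trost allyl transfer to morpholine) should free the hindered C19 acid under neutral conditions that spare the aldehyde, the ketone and the exocyclic alkene.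

Step 16
Reactants: 24 19-acid 7-methyl ester
Product: 26 CNP0412196.1, via sodium carboxylate 25 (not isolated)
Conditions: NaOMe, MeOH, rt; then LiOH, H2O, 50 °C; aq HCl work-up
Reagents that add atoms: lithium hydroxide, [Li+].[OH-]
Why: Methoxide should equilibrate the ester-bearing C6 to the more stable epimer with C7 trans to the quaternary C4 on ring B (the natural configuration), and saponification then gives the diacid, the aldehyde being non-enolisable and C13 a bridgehead.

**Compound list**

1 | ethynyltrimethylsilane | C#C[Si](C)(C)C | starting material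
2 | 2,3-dibromoprop-1-ene | C=C(Br)CBr | starting material
3 | trimethylsilylethynylmagnesium bromide (not isolated) | C[Si](C)(C)C#C[Mg]Br | intermediate
4 | (4-bromopent-4-en-1-yn-1-yl)trimethylsilane | C=C(Br)CC#C[Si](C)(C)C | intermediate
5 | resorcinol | Oc1cccc(O)c1 | starting material
6 | dimethyl 3-oxopentanedioate | COC(=O)CC(=O)CC(=O)OC | starting material
7 | methyl (7-hydroxy-2-oxo-2H-chromen-4-yl)acetate | COC(=O)CC1=CC(=O)Oc2cc(O)ccc12 | intermediate
8 | methyl [7-(tert-butyldimethylsilyloxy)-2-oxo-2H-chromen-4-yl]acetate | COC(=O)CC1=CC(=O)Oc2cc(O[Si](C)(C)C(C)(C)C)ccc12 | intermediate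
9 | methyl [(4R)-7-(tert-butyldimethylsilyloxy)-2-oxochroman-4-yl]acetate | COC(=O)C[C@@H]1CC(=O)Oc2cc(O[Si](C)(C)C(C)(C)C)ccc12 | intermediate
10 | methyl [(3R,4R)-7-(tert-butyldimethylsilyloxy)-3-methyl-2-oxochroman-4-yl]acetate | COC(=O)C[C@@H]1[C@@H](C)C(=O)Oc2cc(O[Si](C)(C)C(C)(C)C)ccc12 | intermediate
11 | 1-chloro-3-iodopropane | ClCCCI | starting material
12 | methyl [(3R,4S)-7-(tert-butyldimethylsilyloxy)-3-(3-chloropropyl)-3-methyl-2-oxochroman-4-yl]acetate | COC(=O)C[C@@H]1[C@@](C)(CCCCl)C(=O)Oc2cc(O[Si](C)(C)C(C)(C)C)ccc12 | intermediate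
13 | alkenylated ester, C6 epimers (12 carrying the 1-[3-(trimethylsilyl)prop-2-ynyl]vinyl group on C6) | COC(=O)C(C(=C)CC#C[Si](C)(C)C)[C@@H]1[C@@](C)(CCCCl)C(=O)Oc2cc(O[Si](C)(C)C(C)(C)C)ccc12 | intermediate
14 | phenol with terminal alkyne, C6 epimers | COC(=O)C(C(=C)CC#C)[C@@H]1[C@@](C)(CCCCl)C(=O)Oc2cc(O)ccc12 | intermediate
15 | spiro enol lactone (ring A closed, C12 ketone, C19–O–C20 bridge) | COC(=O)C(C(=C)CC#C)[C@@H]1[C@@]2(C)CCC[C@@]13C=CC(=O)C=C3OC2=O | intermediate
16 | sodium dionate with C19 allyl ester (not isolated) | COC(=O)C(C(=C)CC#C)[C@@H]1[C@](C)(C(=O)OCC=C)CCC[C@@]12C=CC([O-])=CC2=O.[Na+] | intermediate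
17 | spiro 3-silyloxycyclohexa-2,4-dienone (C20 ketone, C12 OTBS) | COC(=O)C(C(=C)CC#C)[C@@H]1[C@](C)(C(=O)OCC=C)CCC[C@@]12C=CC(O[Si](C)(C)C(C)(C)C)=CC2=O | intermediate
18 | cage ketone (bicyclo[2.2.2]octene, C10–C20(=O)–C13 bridge) | C#CC[C@]23C[C@@H]4C(O[Si](C)(C)C(C)(C)C)=C[C@H]2[C@]1(C4=O)CCC[C@@](C)(C(=O)OCC=C)[C@H]1C3C(=O)OC | intermediate
19 | cage alcohol, C20 epimers (not isolated) | C#CC[C@]23C[C@@H]4C(O[Si](C)(C)C(C)(C)C)=C[C@H]2[C@]1(C4O)CCC[C@@](C)(C(=O)OCC=C)[C@H]1C3C(=O)OC | intermediate
20 | cage aldol (C20 carbinol, C12 ketone) | C#CC[C@]23C[C@@H]4C(=O)C[C@H]2[C@]1(C4O)CCC[C@@](C)(C(=O)OCC=C)[C@H]1C3C(=O)OC | intermediate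
21 | potassium C12–C13 enolate with C20 aldehyde (not isolated) | C#CC[C@]12CC=C([O-])C[C@H]1[C@]3(C=O)CCC[C@@](C)(C(=O)OCC=C)[C@H]3C2C(=O)OC.[K+] | intermediate
22 | C12–C13 TBS enol ether with C20 aldehyde | C#CC[C@]12CC=C(O[Si](C)(C)C(C)(C)C)C[C@H]1[C@]3(C=O)CCC[C@@](C)(C(=O)OCC=C)[C@H]3C2C(=O)OC | intermediate
23 | 19-allyl 7-methyl diester of the target, C6 epimers | C=C1C[C@]23C[C@H]1C(=O)C[C@H]2[C@]1(C=O)CCC[C@@](C)(C(=O)OCC=C)[C@H]1C3C(=O)OC | intermediate
24 | 19-acid 7-methyl ester, C6 epimers | C=C1C[C@]23C[C@H]1C(=O)C[C@H]2[C@]1(C=O)CCC[C@@](C)(C(=O)O)[C@H]1C3C(=O)OC | intermediate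
25 | sodium 19-carboxylate 7-methyl ester with natural C6 (not isolated) | C=C1C[C@]23C[C@H]1C(=O)C[C@H]2[C@]1(C=O)CCC[C@@](C)(C(=O)[O-])[C@H]1[C@@H]3C(=O)OC.[Na+] | intermediate
26 | CNP0412196.1 (12-oxo, 20-formyl gibberellin 7,19-dioic acid) | C=C1C[C@]23C[C@H]1C(=O)C[C@H]2[C@]1(C=O)CCC[C@@](C)(C(=O)O)[C@H]1[C@@H]3C(=O)O | target

**Totals.** Total step count: 16. Longest linear sequence: 15 steps (steps 2–16 from resorcinol); step 1 supplies bromide 4.

**Steps most likely to fail**

Step 9. The phenoxide may transfer the acyl group of another molecule's aryl lactone or be O-alkylated intermolecularly faster than it closes the ring through C10, and prolonged base may isomerise or cleave the product through C6–H. The fallback sets out from 14: two equivalents of sodium allyloxide first open the lactone to the allyl ester resorcinol F1 (as its disodium salt). Its C10, now ortho and para to two phenoxide oxygens, should be C-alkylated by the chloropropyl arm (NaI, DMF) to give sodium dionate 16 directly, where the route is rejoined for silylation. The C10 configuration then rests on sodium chelation between the C20 phenoxide and the C19 ester instead of on the lactone bridge.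

Step 13. The aldolate oxygen may be silylated before fragmentation, or proton transfer may scramble the enolate to C11. The fallback sets out from 20: K2CO3 in MeOH should effect the retro-aldol under equilibrating conditions and give the free keto aldehyde F2. Catalytic t-BuOK in DMSO should then close ring D by base-mediated 5-exo-dig addition of the ketone enolate to the alkyne. The C11 enolate cannot reach the alkyne without forming a trans-fused bicyclo[3.3.0]octane with ring B, so only C13 should react. The route is rejoined at 23.

Step 11. The dienone may dimerise, or fragment to a phenol through C6–H, at the temperature the unactivated alkene requires. The fallback sets out from 17: 1,2-reduction of the dienone carbonyl (NaBH4, CeCl3·7H2O, MeOH) should give the dienol F3, a 2-silyloxycyclohexa-1,3-diene that is no longer a dienone. Its thermal intramolecular Diels–Alder reaction (toluene, 180 °C) should give cage alcohol 19 directly, and the route is rejoined at the acid hydrolysis of step 12.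

**Further compounds**

F1 | step 9 | allyl methyl diester with 2,4-dihydroxyphenyl on C5 (lactone of 14 opened at C19) | COC(=O)C(C(=C)CC#C)[C@@H](c1ccc(O)cc1O)[C@@](C)(CCCCl)C(=O)OCC=C
F2 | step 13 | free keto aldehyde (C12 ketone, C20 formyl, propargyl on C8) | C#CC[C@]12CCC(=O)C[C@H]1[C@]3(C=O)CCC[C@@](C)(C(=O)OCC=C)[C@H]3C2C(=O)OC
F3 | step 11 | spiro 2-silyloxycyclohexa-1,3-diene with C20 carbinol (C20 epimers) | COC(=O)C(C(=C)CC#C)[C@@H]1[C@](C)(C(=O)OCC=C)CCC[C@@]12C=CC(O[Si](C)(C)C(C)(C)C)=CC2O
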